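## Structural features

The target is an achiral diaryl ether with no stereocentre, so no stereocentres stand next to one another and the whole problem is regiochemical. Ring A is a pentasubstituted methyl benzoate (C1 CO2Me, C2 O-aryl, C3 OMe, C4 Cl, C5 OH, C6 H). Ring B is a 2,6-dioxygenated 4-methylbenzoic acid (C1' ether carbon, C2' H, C3' CH3, C4' H, C5' OH, C6' CO2H). The rings are joined only through the oxygen between C2 and C1', which is crowded by CO2Me and OMe on ring A and by CO2H on ring B, so a late aromatic substitution or Ullmann coupling is unattractive. The ring B acid must travel as an ester that can be cleaved without touching the ring A methyl ester, and the two phenols must be masked. Fragile points are the 2,6-dioxygenated benzoic acid (decarboxylation in hot acid), the para-oxygenated phenol of ring A (oxidation to a quinone or spiro-dienone) and the methyl ester (hydrolysis). The second real difficulty is chlorine on C4, between two oxygens and para to the ester, where kinetic chlorination of a 3,5-dioxygenated benzoate is not expected to go. The key step uses the fact that C6'(CO2H)–C5'(OH)–C4'(H)–C3'(CH3) is the C3–C6 segment of a 4-oxygenated 6-methyl-2-pyranone 3-carboxylate, while C1' and C2' can be the two carbons of an ethynyl ether on the C2 oxygen, so ring B is grown around an ether oxygen that is already in place.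

## Logic of the disconnections

17 to 16: the two O–CH2OMe bonds and the O–C(CH3)3 bond are cut. All three masks fall to acid, to which the methyl ester of 17 is inert, so one operation follows the key step. The forward step must not decarboxylate the ring B acid or let formaldehyde-derived cations alkylate ring B.

16 to 9 and 14 (through 15): C6'–C1' and C3'–C2' are cut. This removes ring B and the hindered ether problem together, and leaves a ring A ethynyl ether and a pyranone that already carries ester, oxygen, H and CH3 in the right order. The forward step must bond the oxygen-bearing alkyne carbon to C3 of 14 and must run below the temperature at which 9 decomposes.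

9 to 8 to 6 (through 7): the C(sp)–Si bond and then the O–C(sp) bond are cut. The terminal ynol ether is too labile to carry, so it is released from a silyl-capped form just before use. The O–C(sp) bond comes from a copper-catalysed vinylic C–O coupling followed by elimination, which asks a doubly flanked, ester-chelated phenol to couple and a base to spare the methyl ester.

6 to 5 to 3 (through 4): the O–CH2OMe bond on C5 and then the C2–O bond are cut. In 3 the only hydroxyl has its para position, the future C2, open, so oxidation to the para-quinone 4 places the oxygen there without ambiguity. Reduction gives 5, whose hydroxyls differ (C2-OH chelated to the ester, C5-OH free), so one equivalent of alkylating agent should select C5.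

3 to 2 to 1: the C4–Cl bond is exchanged for C4–Br and the O–CH3 bond is cut. Attack of Cl+ at C4 of a 3,5-dioxygenated benzoate puts the para share of positive charge on the ester-bearing carbon, so it should be the slowest of the three open positions. The 4-bromo isomer 1 is the one that is sold, and copper-mediated halogen exchange transfers that regiochemistry to chlorine. Because 1 is symmetric, mono-methylation raises only a statistical question.

14 to 11 and 12 (through 13) to 10: the C3–carboxyl bond and the O–CH2OMe bond are cut. C3–H of 11 lies between the lactone carbonyl and a chelating acetal oxygen, so kinetic lithiation there and capture by 12 installs the tert-butyl ester in one step. The forward step must favour ring lithiation over deprotonation of the C6 methyl group and avoid double addition.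

## Other disconnections considered

Alternative 1: Ring A is cut at C1–C6 and C2–C3 while ring B stays fused to a furanone. Forward, 1,1-dimethoxy-3-(trimethylsilyloxy)buta-1,3-diene A2 would add to the exocyclic double bond of methyl (2Z)-[4-(methoxymethoxy)-6-methyl-3-oxo-1-benzofuran-2(3H)-ylidene]acetate A1, its CH2 terminus to the ester-bearing carbon and its acetal carbon to the furanone C2, and acid work-up would give the spiro methoxy-enone A3.
- In its favour: this is a normal-demand cycloaddition of a matched pair with close analogy in grisan syntheses, and no ynol ether is handled; on both points it is the better of the two plans. C4 of A3 is the alpha carbon of a vinylogous ester, so chlorine should enter there without the halogen exchange the chosen route needs. Opening the furanone at its carbonyl would free the ring B acid directly, so no orthogonal ester is required.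
- Against it: the acetal carbon must bond to a fully substituted, oxygen-bearing carbon. Two stereocentres are made only to be destroyed. After the key step ring A still needs chlorination, dehydrogenation across C1–C6 and hydrolytic C–C cleavage.
- Comparison: three or four steps follow the key step against one, and A1 needs its own multi-step preparation from an orcinol derivative, so step economy is equal at best. The chosen plan is more convergent and reaches the aromatic oxidation level directly.

Alternative 2: Ring A is cut at C1–C2 and C3–C4. Forward, the anion of dimethyl 2-[2-(tert-butoxycarbonyl)-3-(methoxymethoxy)-5-methylphenoxy]propanedioate A4 would add to methyl (2E)-4-oxopent-2-enoate A5 at the carbon beta to the ketone, and the methyl ketone enolate would close onto a malonate ester to give the cyclohexane-1,3-dione A6.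
- In its favour: the crowded ether is made by alkylating a phenol with a bromomalonate, which is equal to the chosen plan in avoiding aromatic substitution and better in avoiding the ynol ether. The partners are cheap. C4 lies between two carbonyls, so chlorination there is inherently regioselective and can also supply the oxidation needed for aromatisation.
- Against it: the extra ester on C2 must be removed selectively beside two other esters. The resulting 3,5-dioxygenated ring has to be methylated on the C3 oxygen only, with little intrinsic bias. The hindered tertiary malonate anion may add reversibly.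
- Comparison: four or five steps follow the key step. The chosen plan joins the rings only after ring A is fully differentiated, which is its main structural advantage. Alternative 2 is better on raw-material cost and chlorine placement and worse on step count and the C3/C5 oxygen problem.

Alternative 3: Ring B is cut at C1'–C2' and C5'–C6'. Forward, 1-methoxy-3-methyl-1-(trimethylsilyloxy)buta-1,3-diene A8 would add to the triple bond of methyl 2-{[3-(tert-butoxy)-3-oxoprop-1-yn-1-yl]oxy}-4-chloro-3-methoxy-5-(methoxymethoxy)benzoate A7, CH2 terminus to the aryloxy-bearing carbon and ketene-acetal carbon to the ester-bearing carbon. Loss of methanol and desilylation would give the salicylate A9.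
- In its favour: the electron demand is normal, with a strongly polarised diene, and both partners dictate the same regiochemistry. A7 should tolerate heat far better than 9. C5'-OH emerges free, so the endgame is the same single acidolysis. On reactivity and thermal tolerance this alternative is probably the better one.
- Against it: A7 must be made from 9 by deprotonation and acylation beside a methyl ester, one more step on the longest line. The aryloxy donor lowers the electrophilicity of the alkyne at the carbon that must take the diene terminus next to the crowded ring A. A8 is moisture-sensitive and needs its own two-step preparation.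
- Comparison: the same ring and the same number of skeletal bonds are formed, and the step count is equal within one step. The chosen plan uses 9 directly and draws four ring B carbons with oxygen and methyl from a cheap lactone. Alternative 3 is kept as the fallback for step 9.

Key step: step 9

Remark: (2,2-dibromoethenyl)tri(propan-2-yl)silane, the two-carbon reagent of step 5, is taken as an available reagent and its preparation is not counted as a step.

## Steps

Step 1
Reactants: 1 methyl 4-bromo-3,5-dihydroxybenzoate
Product: 2 methyl 4-bromo-3-hydroxy-5-methoxybenzoate
Conditions: MeI (1.0 equiv), K2CO3 (1.0 equiv), DMF, rt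
Reagents that add atoms: iodomethane, CI
Why: Williamson O-methylation; the two hydroxyls of 1 are equivalent by symmetry, so only the degree of alkylation has to be controlled, which one equivalent of MeI and recycling of recovered 1 should handle.

Step 2
Reactants: 2 methyl 4-bromo-3-hydroxy-5-methoxybenzoate
Product: 3 methyl 4-chloro-3-hydroxy-5-methoxybenzoate
Conditions: CuCl (4 equiv), DMF, 140 °C, N2, no added base
Reagents that add atoms: copper monochloride (CuCl), [Cu+].[Cl-]
Why: Copper-mediated aromatic halogen exchange (aryl bromide to aryl chloride with excess CuCl in a dipolar aprotic solvent), driven by the stronger C–Cl bond and the excess of chloride. It fixes chlorine at the position that direct chlorination is not expected to favour.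

Step 3
Reactants: 3 methyl 4-chloro-3-hydroxy-5-methoxybenzoate
Product: 5 methyl 4-chloro-2,5-dihydroxy-3-methoxybenzoate, via chloroquinone 4 (not isolated)
Conditions: (KSO3)2NO (2.5 equiv), KH2PO4, Aliquat 336 (cat.), CH2Cl2/H2O, rt; then Na2S2O4 (aq)
Reagents that add atoms: dipotassium nitrosodisulfonate, (KSO3)2NO, [K+].[K+].[O-]S(=O)(=O)N([O])S(=O)(=O)[O-]
Why: Teuber oxidation; the nitroxyl radical abstracts the phenolic hydrogen and a second equivalent couples at the open para carbon (the future C2), which should give para-quinone 4 and not an ortho-quinone. Reduction with Na2S2O4 in the same flask gives hydroquinone 5, so the electrophilic ester-bearing quinone is never handled.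

Step 4
Reactants: 5 methyl 4-chloro-2,5-dihydroxy-3-methoxybenzoate
Product: 6 methyl 4-chloro-2-hydroxy-3-methoxy-5-(methoxymethoxy)benzoate
Conditions: MOMCl (1.1 equiv), i-Pr2NEt, CH2Cl2, 0 °C, degassed
Reagents that add atoms: chloromethyl methyl ether, COCCl
Why: Selective O-alkylation; the C2 hydroxyl is hydrogen-bonded to the ester carbonyl and flanked on both sides, so the C5 hydroxyl, more acidic (ortho chlorine) and more accessible, should take the single equivalent of MOMCl.

Step 5
Reactants: 6 methyl 4-chloro-2-hydroxy-3-methoxy-5-(methoxymethoxy)benzoate
Product: 8 methyl 4-chloro-3-methoxy-5-(methoxymethoxy)-2-{[(triisopropylsilyl)ethynyl]oxy}benzoate, via bromoenol ether 7 (not isolated)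
Conditions: CuI (15 mol%), 2,2'-bipyridine (30 mol%), K3PO4, PhMe, 110 °C; then t-BuOK, THF, 0 °C
Reagents that add atoms: (2,2-dibromoethenyl)tri(propan-2-yl)silane, BrC(Br)=C[Si](C(C)C)(C(C)C)C(C)C
Why: Copper-catalysed C–O coupling of a phenol with a 1,1-dibromoalkene (Ullmann-type vinylic substitution at the C–Br bond trans to silicon), then base-induced anti-elimination of HBr from bromoenol ether 7. The O–C(sp) bond is made without a free terminal ynol ether, and the TIPS cap makes 8 storable.

Step 6
Reactants: 8 methyl 4-chloro-3-methoxy-5-(methoxymethoxy)-2-{[(triisopropylsilyl)ethynyl]oxy}benzoate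
Product: 9 methyl 4-chloro-2-(ethynyloxy)-3-methoxy-5-(methoxymethoxy)benzoate
Conditions: Bu4NF (1.1 equiv), wet THF, −40 → 0 °C, short contact, used at once
Reagents that add atoms: none
Why: Fluoride-induced protodesilylation of a silylalkyne; low temperature and the absence of acid should preserve the terminal ynol ether, which goes straight into step 9.

Step 7
Reactants: 10 4-hydroxy-6-methyl-2H-pyran-2-one (triacetic acid lactone)
Product: 11 4-(methoxymethoxy)-6-methyl-2H-pyran-2-one
Conditions: MOMCl, i-Pr2NEt, CH2Cl2, 0 °C → rt
Reagents that add atoms: chloromethyl methyl ether, COCCl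
Why: O-alkylation of the vinylogous acid with a hard electrophile; the 4-alkoxy-2-pyranone is the expected major product over the 2-alkoxy-4-pyranone isomer, as in the usual 4-O-alkylation of this lactone.

Step 8
Reactants: 11 4-(methoxymethoxy)-6-methyl-2H-pyran-2-one; 12 di-tert-butyl dicarbonate
Product: 14 tert-butyl 4-(methoxymethoxy)-6-methyl-2-oxo-2H-pyran-3-carboxylate, via lithiopyranone 13 (not isolated)
Conditions: n-BuLi (1.05 equiv), THF, −78 °C; then transferred into 12 (1.5 equiv), THF, −78 → −40 °C
Reagents that add atoms: none
Why: Kinetic ring lithiation of a 4-alkoxy-6-methyl-2-pyranone at C3, the carbon between the lactone carbonyl and the chelating acetal oxygen, followed by acylation of the vinyllithium with 12. Inverse addition into excess 12 should suppress proton transfer to the more acidic product and double addition.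

Step 9
Reactants: 9 methyl 4-chloro-2-(ethynyloxy)-3-methoxy-5-(methoxymethoxy)benzoate; 14 tert-butyl 4-(methoxymethoxy)-6-methyl-2-oxo-2H-pyran-3-carboxylate
Product: 16 methyl 2-[2-(tert-butoxycarbonyl)-3-(methoxymethoxy)-5-methylphenoxy]-4-chloro-3-methoxy-5-(methoxymethoxy)benzoate, via bicyclic lactone 15 (not isolated)
Conditions: 14 (2.5 equiv), PhMe (1 M), BHT (cat.), K2CO3 (solid), sealed tube, 100 °C
Reagents that add atoms: none
Why: Inverse-electron-demand Diels–Alder reaction followed by cycloreversion: the HOMO of ynol ether 9, largest at its terminal carbon, meets the LUMO of pyranone 14, which is lowered by the lactone carbonyl and the C3 ester and is largest at C6. Bond formation is asynchronous, terminal CH to C6 running ahead of C(OAr) to C3, and gives the 2-oxabicyclo[2.2.2]octadienone 15. 15 then expels CO2 in a retro-[4+2] step driven by aromatisation, so ring B appears directly as the benzene. The closest known chemistry is the addition of ketene acetals, ynamines and alkoxyalkynes to 3-alkoxycarbonyl-2-pyranones with loss of CO2 to give benzoates. Ring B is closed by an intermolecular [4+2] cycloaddition that makes C6'–C1' and C3'–C2' in one operation, and the six-membered carbocycle is what survives extrusion of the lactone bridge. The two bridgehead stereocentres of 15 are transient and vanish with CO2, so no stereocontrol is needed. The selectivity required is regiochemical, O-aryl ortho to the ester, and it is secured by the matched polarisation of the partners (oxygen donor on the alkyne, vinylogous acceptor terminus C6 on the diene). Acid-free conditions, a radical inhibitor, high concentration and an excess of 14 protect the ynol ether, because the C4 alkoxy and C6 methyl groups make 14 a slow diene that needs heat.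

Step 10
Reactants: 16 methyl 2-[2-(tert-butoxycarbonyl)-3-(methoxymethoxy)-5-methylphenoxy]-4-chloro-3-methoxy-5-(methoxymethoxy)benzoate
Product: 17 2-[3-chloro-4-hydroxy-2-methoxy-6-(methoxycarbonyl)phenoxy]-6-hydroxy-4-methylbenzoic acid (target)
Conditions: TFA/CH2Cl2 (1:2), H2O (5 equiv), 0 °C → rt
Reagents that add atoms: none
Why: Acidolysis; the tert-butyl ester fragments through the tert-butyl cation and both MOM acetals hydrolyse, while the methyl ester and the diaryl ether are inert to TFA at room temperature. Water captures the methoxymethyl cation before it can alkylate the electron-rich ring B, and the low temperature guards the 2,6-dioxygenated acid against decarboxylation.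

## Compound list

1 | methyl 4-bromo-3,5-dihydroxybenzoate | COC(=O)c1cc(O)c(Br)c(O)c1 | starting material
2 | methyl 4-bromo-3-hydroxy-5-methoxybenzoate | COC(=O)c1cc(O)c(Br)c(OC)c1 | intermediate
3 | methyl 4-chloro-3-hydroxy-5-methoxybenzoate | COC(=O)c1cc(O)c(Cl)c(OC)c1 | intermediate
4 | methyl 4-chloro-5-methoxy-3,6-dioxocyclohexa-1,4-diene-1-carboxylate | COC(=O)C1=CC(=O)C(Cl)=C(OC)C1=O | intermediate
5 | methyl 4-chloro-2,5-dihydroxy-3-methoxybenzoate | COC(=O)c1cc(O)c(Cl)c(OC)c1O | intermediate
6 | methyl 4-chloro-2-hydroxy-3-methoxy-5-(methoxymethoxy)benzoate | COC(=O)c1cc(OCOC)c(Cl)c(OC)c1O | intermediate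
7 | methyl 2-{[(Z)-1-bromo-2-(triisopropylsilyl)ethenyl]oxy}-4-chloro-3-methoxy-5-(methoxymethoxy)benzoate | COC(=O)c1cc(OCOC)c(Cl)c(OC)c1O/C(Br)=C/[Si](C(C)C)(C(C)C)C(C)C | intermediate
8 | methyl 4-chloro-3-methoxy-5-(methoxymethoxy)-2-{[(triisopropylsilyl)ethynyl]oxy}benzoate | COC(=O)c1cc(OCOC)c(Cl)c(OC)c1OC#C[Si](C(C)C)(C(C)C)C(C)C | intermediate
9 | methyl 4-chloro-2-(ethynyloxy)-3-methoxy-5-(methoxymethoxy)benzoate | COC(=O)c1cc(OCOC)c(Cl)c(OC)c1OC#C | intermediate
10 | 4-hydroxy-6-methyl-2H-pyran-2-one (triacetic acid lactone) | Cc1cc(O)cc(=O)o1 | starting material
11 | 4-(methoxymethoxy)-6-methyl-2H-pyran-2-one | Cc1cc(OCOC)cc(=O)o1 | intermediate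
12 | di-tert-butyl dicarbonate | CC(C)(C)OC(=O)OC(=O)OC(C)(C)C | starting material
13 | 3-lithio-4-(methoxymethoxy)-6-methyl-2H-pyran-2-one | [Li]c1c(OCOC)cc(C)oc1=O | intermediate
14 | tert-butyl 4-(methoxymethoxy)-6-methyl-2-oxo-2H-pyran-3-carboxylate | O=C1OC(C)=CC(OCOC)=C1C(=O)OC(C)(C)C | intermediate
15 | tert-butyl 5-[3-chloro-2-methoxy-6-(methoxycarbonyl)-4-(methoxymethoxy)phenoxy]-8-(methoxymethoxy)-1-methyl-3-oxo-2-oxabicyclo[2.2.2]octa-5,7-diene-4-carboxylate (racemic; the bicycle allows one relative configuration of the two bridgeheads) | CC12OC(=O)C(C(=O)OC(C)(C)C)(C(OCOC)=C1)C(Oc1c(OC)c(Cl)c(OCOC)cc1C(=O)OC)=C2 | intermediate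
16 | methyl 2-[2-(tert-butoxycarbonyl)-3-(methoxymethoxy)-5-methylphenoxy]-4-chloro-3-methoxy-5-(methoxymethoxy)benzoate | COC(=O)c1cc(OCOC)c(Cl)c(OC)c1Oc1cc(C)cc(OCOC)c1C(=O)OC(C)(C)C | intermediate
17 | 2-[3-chloro-4-hydroxy-2-methoxy-6-(methoxycarbonyl)phenoxy]-6-hydroxy-4-methylbenzoic acid | COC(=O)c1cc(O)c(Cl)c(OC)c1Oc1cc(C)cc(O)c1C(=O)O | target

Total step count: 10. Longest linear sequence: 8 steps (steps 1–6, 9 and 10); steps 7 and 8 form the second branch.

## Least certain steps and fallbacks

Step 9 (key step). The likeliest failure is that thermal oligomerisation or adventitious hydration of the ynol ether outruns cycloaddition. The C4 alkoxy and C6 methyl groups make 14 a push–pull, weakly electrophilic diene, and the ester-bearing aryl group makes the alkyne of 9 less nucleophilic than an alkyl ynol ether. The fallback reverses the electron demand. It sets out from 9: deprotonation with LiN(i-Pr)2 in THF at −78 °C and capture of the acetylide with 12 should give methyl 2-{[3-(tert-butoxy)-3-oxoprop-1-yn-1-yl]oxy}-4-chloro-3-methoxy-5-(methoxymethoxy)benzoate F1. Diels–Alder addition of 1-methoxy-3-methyl-1-(trimethylsilyloxy)buta-1,3-diene to F1 (PhMe, 80 °C, then mild desilylating work-up), with loss of methanol, should give methyl 2-[2-(tert-butoxycarbonyl)-3-hydroxy-5-methylphenoxy]-4-chloro-3-methoxy-5-(methoxymethoxy)benzoate F2. The acidolysis of step 10 applied to F2 rejoins the route at 17.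

Step 5. The phenoxide of 6 is flanked on both sides and chelated by the ester, so C–O bond formation at copper may be slow, and consumption of the dibromoalkene by elimination or cleavage of the ester at 110 °C may then compete. The fallback is the classical vinyl ether route and sets out from 6. Alkylation with excess 1,2-dibromoethane (K2CO3, DMF) should give methyl 2-(2-bromoethoxy)-4-chloro-3-methoxy-5-(methoxymethoxy)benzoate F3. Elimination with t-BuOK in THF gives methyl 4-chloro-2-(ethenyloxy)-3-methoxy-5-(methoxymethoxy)benzoate F4. Addition of Br2 in CH2Cl2 at −78 °C gives racemic methyl 4-chloro-2-(1,2-dibromoethoxy)-3-methoxy-5-(methoxymethoxy)benzoate F5. Double dehydrobromination with excess t-BuOK (THF, −78 → 0 °C) rejoins the route at 9.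

Step 8. Deprotonation of the C6 methyl group, which gives the more stable extended anion, or addition of n-BuLi to the lactone may compete with ring lithiation, and proton transfer from product to 13 may erode conversion. The fallback fixes the metalation site with a halogen and sets out from 11. Bromination with NBS in MeCN should give 3-bromo-4-(methoxymethoxy)-6-methyl-2H-pyran-2-one F6. Bromine–magnesium exchange with i-PrMgCl·LiCl in THF at −40 °C and capture with 12 rejoins the route at 14.

Step 3. Hydrogen abstraction from a phenol that carries an ester and a chlorine may be slow, and the ester-activated quinone may suffer conjugate addition of water or over-oxidation before it is reduced. The fallback replaces the radical oxidation by ionic para-hydroxylation of the phenolate and sets out from 3. Elbs oxidation (K2S2O8, aqueous NaOH, then acid hydrolysis of the aryl sulfate) also saponifies the ester and should give 4-chloro-2,5-dihydroxy-3-methoxybenzoic acid F7. Fischer esterification (MeOH, H2SO4) rejoins the route at 5.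

Step 2. Exchange at a carbon flanked by two substituents may stop short of completion, and reductive loss of halogen or copper-mediated self-condensation of the free phenol may intervene at 140 °C. The fallback moves the halogen change to low temperature through an arylmagnesium and sets out from 2. Protection with MOMCl and i-Pr2NEt gives methyl 4-bromo-3-methoxy-5-(methoxymethoxy)benzoate F8. Bromine–magnesium exchange with i-PrMgCl·LiCl (THF, −20 °C) and quenching with C2Cl6 gives methyl 4-chloro-3-methoxy-5-(methoxymethoxy)benzoate F9. Removal of the MOM group with HCl in MeOH rejoins the route at 3.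

## Further compounds

F1 | step 9 | methyl 2-{[3-(tert-butoxy)-3-oxoprop-1-yn-1-yl]oxy}-4-chloro-3-methoxy-5-(methoxymethoxy)benzoate | COC(=O)c1cc(OCOC)c(Cl)c(OC)c1OC#CC(=O)OC(C)(C)C
F2 | step 9 | methyl 2-[2-(tert-butoxycarbonyl)-3-hydroxy-5-methylphenoxy]-4-chloro-3-methoxy-5-(methoxymethoxy)benzoate | COC(=O)c1cc(OCOC)c(Cl)c(OC)c1Oc1cc(C)cc(O)c1C(=O)OC(C)(C)C
F3 | step 5 | methyl 2-(2-bromoethoxy)-4-chloro-3-methoxy-5-(methoxymethoxy)benzoate | COC(=O)c1cc(OCOC)c(Cl)c(OC)c1OCCBr
F4 | step 5 | methyl 4-chloro-2-(ethenyloxy)-3-methoxy-5-(methoxymethoxy)benzoate | COC(=O)c1cc(OCOC)c(Cl)c(OC)c1OC=C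
F5 | step 5 | methyl 4-chloro-2-(1,2-dibromoethoxy)-3-methoxy-5-(methoxymethoxy)benzoate (racemic) | COC(=O)c1cc(OCOC)c(Cl)c(OC)c1OC(Br)CBr
F6 | step 8 | 3-bromo-4-(methoxymethoxy)-6-methyl-2H-pyran-2-one | Cc1cc(OCOC)c(Br)c(=O)o1
F7 | step 3 | 4-chloro-2,5-dihydroxy-3-methoxybenzoic acid | OC(=O)c1cc(O)c(Cl)c(OC)c1O
F8 | step 2 | methyl 4-bromo-3-methoxy-5-(methoxymethoxy)benzoate | COC(=O)c1cc(OCOC)c(Br)c(OC)c1
F9 | step 2 | methyl 4-chloro-3-methoxy-5-(methoxymethoxy)benzoate | COC(=O)c1cc(OCOC)c(Cl)c(OC)c1
A1 | alternative 1 | methyl (2Z)-[4-(methoxymethoxy)-6-methyl-3-oxo-1-benzofuran-2(3H)-ylidene]acetate | COC(=O)/C=C1\Oc2cc(C)cc(OCOC)c2C1=O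
A2 | alternative 1 | 1,1-dimethoxy-3-(trimethylsilyloxy)buta-1,3-diene | COC(OC)=CC(=C)O[Si](C)(C)C
A3 | alternative 1 | methyl 6'-methoxy-4-(methoxymethoxy)-6-methyl-3,4'-dioxo-3H-spiro[1-benzofuran-2,1'-cyclohex-5'-ene]-2'-carboxylate (racemic, relative configuration left open) | COC(=O)C1CC(=O)C=C(OC)C12Oc1cc(C)cc(OCOC)c1C2=O
A4 | alternative 2 | dimethyl 2-[2-(tert-butoxycarbonyl)-3-(methoxymethoxy)-5-methylphenoxy]propanedioate | COC(=O)C(Oc1cc(C)cc(OCOC)c1C(=O)OC(C)(C)C)C(=O)OC
A5 | alternative 2 | methyl (2E)-4-oxopent-2-enoate | COC(=O)/C=C/C(C)=O
A6 | alternative 2 | dimethyl 1-[2-(tert-butoxycarbonyl)-3-(methoxymethoxy)-5-methylphenoxy]-2,4-dioxocyclohexane-1,6-dicarboxylate (racemic, mixture of diastereomers) | COC(=O)C1CC(=O)CC(=O)C1(Oc1cc(C)cc(OCOC)c1C(=O)OC(C)(C)C)C(=O)OC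
A7 | alternative 3 | methyl 2-{[3-(tert-butoxy)-3-oxoprop-1-yn-1-yl]oxy}-4-chloro-3-methoxy-5-(methoxymethoxy)benzoate | COC(=O)c1cc(OCOC)c(Cl)c(OC)c1OC#CC(=O)OC(C)(C)C
A8 | alternative 3 | 1-methoxy-3-methyl-1-(trimethylsilyloxy)buta-1,3-diene | COC(O[Si](C)(C)C)=CC(C)=C
A9 | alternative 3 | methyl 2-[2-(tert-butoxycarbonyl)-3-hydroxy-5-methylphenoxy]-4-chloro-3-methoxy-5-(methoxymethoxy)benzoate | COC(=O)c1cc(OCOC)c(Cl)c(OC)c1Oc1cc(C)cc(O)c1C(=O)OC(C)(C)C
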